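**Plan**

1. Retrosynthesis: the O1–C2 aryl ether is cut first (a phenol closing onto a secondary carbinol with inversion), and the carbinol goes back to a methyl ketone, which is the hemiketal of a 2-methoxy-2-methylchroman. That ketal is cut at C3–C4 and O1–C2 into an ortho-quinone methide and 2-methoxypropene; the aryl–CH(OH) bond and the naphthyl C–Br bond are cut last.
2. Enabling feature: the pyran atoms O1, C2, C3 and C4 hang on a 2-substituted resorcinol whose two hydroxyls are equivalent. C4 with its naphthyl is therefore the methide terminus of one single ortho-quinone methide, C2–C3 is an enol ether, and the unused hydroxyl becomes the C5 phenol.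
3. Forward: naphthalene-1,8-diol is methylated and brominated at C4, and its Grignard reagent is joined to 2,6-dihydroxybenzaldehyde. A chiral phosphoric acid then closes the pyran ring as the methyl ketal by oxa-[4+2] cycloaddition.
4. The ketal is hydrolysed, its open-chain ketone is reduced by an alcohol dehydrogenase, and the pyran ring is closed again at O1–C2 by a Mitsunobu reaction.
5. Stereochemistry: C4 (S) comes from the chiral phosphate in the cycloaddition. C2 (R) comes from the enzyme-set (S)-carbinol and SN2 inversion, so the 2,4-trans relation does not depend on substrate bias.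
6. C2 is deliberately not left to hydride reduction of the ketal-derived oxocarbenium ion: the peri C5 hydroxyl holds the naphthyl pseudoaxial, and a hydride would have to enter syn to it to give the trans isomer.

Key step: step 4

Assumption: the (R)-configured phosphoric acid is taken to shield the face that leads to 4S; if the sense turns out opposite, its (S)-enantiomer is used and nothing else changes.

**Route**

Step 1
Reactants: 1 naphthalene-1,8-diol
Product: 2 1,8-dimethoxynaphthalene
Conditions: MeI (3 equiv), K2CO3 (3 equiv), DMF, 50 °C, N2
Reagents that add atoms: iodomethane, CI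
Why: Double Williamson etherification of the peri-diol under carbonate base, where heating in DMF overcomes the hydrogen bond that slows methylation at the 8-methoxy-1-naphthol stage.

Step 2
Reactants: 2 1,8-dimethoxynaphthalene
Product: 3 4-bromo-1,8-dimethoxynaphthalene
Conditions: NBS (1.0 equiv), MeCN, 0 °C → rt, dark
Reagents that add atoms: N-bromosuccinimide, O=C1CCC(=O)N1Br
Why: Electrophilic aromatic bromination of the activated naphthalene goes para to a methoxy group (C4) in preference to the ortho positions, and one equivalent of reagent in acetonitrile should stop at the monobromide.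

Step 3
Reactants: 3 4-bromo-1,8-dimethoxynaphthalene; 4 2,6-dihydroxybenzaldehyde
Product: 6 2-[(4,5-dimethoxynaphthalen-1-yl)(hydroxy)methyl]benzene-1,3-diol (racemic), via arylmagnesium bromide 5 (not isolated)
Conditions: 3 (3.5 equiv), Mg, I2 (cat.), THF, 50 °C; then 4 (1 equiv), THF, 0 °C → rt; NaH2PO4/Na2HPO4 buffer (pH 7)
Reagents that add atoms: none
Why: Grignard addition to the aldehyde, in which two equivalents of 5 are consumed by the phenols and the third adds to the magnesium-chelated formyl group as in the usual preparation of ortho-hydroxybenzhydrols from salicylaldehydes, while the neutral buffered work-up spares the easily ionized doubly benzylic alcohol; the carbinol centre is racemic and is erased in step 4.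

Step 4
Reactants: 6 2-[(4,5-dimethoxynaphthalen-1-yl)(hydroxy)methyl]benzene-1,3-diol (racemic); 7 2-methoxypropene
Product: 9 (2R,4S)-4-(4,5-dimethoxynaphthalen-1-yl)-2-methoxy-2-methylchroman-5-ol, via ortho-quinone methide 8 (not isolated)
Conditions: (R)-3,3'-bis(2,4,6-triisopropylphenyl)-1,1'-binaphthyl-2,2'-diyl hydrogen phosphate (10 mol %), 7 (5 equiv), 4 Å molecular sieves, CH2Cl2/toluene, −40 °C, slow addition of 6; Et3N quench
Reagents that add atoms: none
Why: The acid dehydrates the doubly benzylic carbinol to ortho-quinone methide 8 and remains hydrogen-bonded to its carbonyl oxygen and to the spare phenol; the CH2 terminus of 2-methoxypropene attacks the methide carbon (C3–C4) and the quinone methide oxygen captures the methoxy-stabilized cation so formed (O1–C2), an asynchronous inverse-electron-demand oxa-[4+2] cycloaddition. The closest known reaction type is the chiral phosphoric acid-catalysed [4+2] cycloaddition of ortho-quinone methides, made in situ from ortho-hydroxybenzhydrols, with enamides, vinyl sulfides and other electron-rich alkenes. The pyran ring closes by this cycloaddition, the second bond forming as a 6-exo-trig attack of oxygen on the oxocarbenium carbon. C4 is set by the chiral phosphate, which shields one face of the planar methide in the hydrogen-bonded ion pair, whereas the ketal centre C2 follows the methoxy-endo approach and does not matter because step 5 erases it. The step needs enantiofacial control at C4 and chemoselectivity for the enol ether over the resorcinol ring of a second molecule: the first rests on two-point binding of the acid to a quinone methide that is unique because the two resorcinol hydroxyls are equivalent, the second on the excess of the much more nucleophilic enol ether, the slow addition of 6 and the low temperature. The sieves take up the water released, and any 2-methoxyprop-2-yl ether formed on the C5 hydroxyl, like any 4H-chromene formed by loss of methanol, converges on 10 in step 5.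

Step 5
Reactants: 9 (2R,4S)-4-(4,5-dimethoxynaphthalen-1-yl)-2-methoxy-2-methylchroman-5-ol
Product: 10 (2R,4S)-4-(4,5-dimethoxynaphthalen-1-yl)-2-methylchromane-2,5-diol
Conditions: 0.1 M aq HCl, THF, 0 °C → rt
Reagents that add atoms: water, O
Why: Acid-catalysed ketal hydrolysis through the cyclic oxocarbenium ion exchanges methoxy for hydroxy under conditions too mild to touch the C4–H stereocentre, and since the hemiketal anomers interconvert through the open-chain ketone the configuration at C2 is immaterial.

Step 6
Reactants: 10 (2R,4S)-4-(4,5-dimethoxynaphthalen-1-yl)-2-methylchromane-2,5-diol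
Product: 12 (2S,4S)-4-(2,6-dihydroxyphenyl)-4-(4,5-dimethoxynaphthalen-1-yl)butan-2-ol, via open-chain methyl ketone 11 (not isolated)
Conditions: alcohol dehydrogenase ADH-A (Rhodococcus ruber), NAD+ (cat.), i-PrOH (20% v/v), KH2PO4/K2HPO4 buffer pH 7.5, 30 °C, N2
Reagents that add atoms: none
Why: Enzymatic carbonyl reduction, in which the hemiketal opens reversibly to methyl ketone 11 and the (S)-selective alcohol dehydrogenase transfers hydride from NADH to its Re face (methyl in the small pocket, the diarylethyl chain in the large one), so that the carbinol should be set S by the enzyme independently of C4 while 2-propanol regenerates the cofactor.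

Step 7
Reactants: 12 (2S,4S)-4-(2,6-dihydroxyphenyl)-4-(4,5-dimethoxynaphthalen-1-yl)butan-2-ol
Product: 13 (2R,4S)-4-(4,5-dimethoxynaphthalen-1-yl)-2-methylchroman-5-ol (cladonaphchrom A)
Conditions: PPh3, DIAD, THF (0.02 M), 0 °C → rt
Reagents that add atoms: none
Why: Intramolecular Mitsunobu etherification, in which the alkoxyphosphonium of the secondary alcohol is displaced by one of the two equivalent phenols in a 6-exo-tet SN2 closure with inversion (2S carbinol to 2R ether), placing the methyl trans to the naphthyl at the untouched C4 and leaving the second phenol as the C5 hydroxyl.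

**Compound list**

1 | naphthalene-1,8-diol | Oc1cccc2cccc(O)c12 | starting material
2 | 1,8-dimethoxynaphthalene | COc1cccc2cccc(OC)c12 | intermediate
3 | 4-bromo-1,8-dimethoxynaphthalene | COc1cccc2c(Br)ccc(OC)c12 | intermediate
4 | 2,6-dihydroxybenzaldehyde | O=Cc1c(O)cccc1O | starting material
5 | (4,5-dimethoxynaphthalen-1-yl)magnesium bromide | COc1cccc2c([Mg]Br)ccc(OC)c12 | intermediate
6 | 2-[(4,5-dimethoxynaphthalen-1-yl)(hydroxy)methyl]benzene-1,3-diol (racemic) | COc1cccc2c(C(O)c3c(O)cccc3O)ccc(OC)c12 | intermediate
7 | 2-methoxypropene | C=C(C)OC | starting material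
8 | (6E)-6-[(4,5-dimethoxynaphthalen-1-yl)methylidene]-5-hydroxycyclohexa-2,4-dien-1-one (ortho-quinone methide, naphthyl anti to the ring carbonyl) | O=C1C=CC=C(O)/C1=C\c1ccc(OC)c2c(OC)cccc12 | intermediate
9 | (2R,4S)-4-(4,5-dimethoxynaphthalen-1-yl)-2-methoxy-2-methylchroman-5-ol (methoxy cis to the naphthyl; the C2 epimer may accompany it) | COc1cccc2c([C@@H]3C[C@](C)(OC)Oc4cccc(O)c43)ccc(OC)c12 | intermediate
10 | (2R,4S)-4-(4,5-dimethoxynaphthalen-1-yl)-2-methylchromane-2,5-diol (cyclic hemiketal, 2-hydroxyl drawn cis to the naphthyl; anomers equilibrate) | COc1cccc2c([C@@H]3C[C@](C)(O)Oc4cccc(O)c43)ccc(OC)c12 | intermediate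
11 | (4S)-4-(2,6-dihydroxyphenyl)-4-(4,5-dimethoxynaphthalen-1-yl)butan-2-one | COc1cccc2c([C@H](CC(C)=O)c3c(O)cccc3O)ccc(OC)c12 | intermediate
12 | (2S,4S)-4-(2,6-dihydroxyphenyl)-4-(4,5-dimethoxynaphthalen-1-yl)butan-2-ol | COc1cccc2c([C@H](C[C@H](C)O)c3c(O)cccc3O)ccc(OC)c12 | intermediate
13 | (2R,4S)-4-(4,5-dimethoxynaphthalen-1-yl)-2-methylchroman-5-ol, 2,4-trans (cladonaphchrom A) | COc1cccc2c([C@@H]3C[C@@H](C)Oc4cccc(O)c43)ccc(OC)c12 | target

**Step count and risks**

Total step count: 7. Longest linear sequence: 7 steps (1 to 13); 4 and 7 enter as bought.

Steps most likely to fail: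

Step 4 (key step). What may go wrong: facial discrimination at C4 may be weak, because so stabilized a diarylmethyl cation can add the enol ether as a loose ion pair or by an uncatalysed background path. Fallback: control at C4 is given up in the cycloaddition and won back by the enzyme. Setting out from 6, the achiral acid diphenyl phosphate under otherwise the same conditions should give the racemic ketal, that is 9 mixed with (2S,4R)-4-(4,5-dimethoxynaphthalen-1-yl)-2-methoxy-2-methylchroman-5-ol F1. Hydrolysis as in step 5 gives 10 mixed with (2S,4R)-4-(4,5-dimethoxynaphthalen-1-yl)-2-methylchromane-2,5-diol F2. The alcohol dehydrogenase of step 6, which should fix the new carbinol as S on either antipode, reduces ketone 11 and (4R)-4-(2,6-dihydroxyphenyl)-4-(4,5-dimethoxynaphthalen-1-yl)butan-2-one F3 to 12 and (2S,4R)-4-(2,6-dihydroxyphenyl)-4-(4,5-dimethoxynaphthalen-1-yl)butan-2-ol F4. These two are diastereomers and are parted by chromatography, and the route is rejoined at 12.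

Step 3. What may go wrong: the doubly deprotonated aldehyde may be too insoluble or too deactivated for complete addition, and most of the Grignard reagent is spent as a base. Fallback: the phenols are masked with a group that comes off without acid. Setting out from 4, allyl bromide and K2CO3 in DMF give 2,6-bis(allyloxy)benzaldehyde F5. One equivalent of 5 in THF at 0 °C adds to it to give [2,6-bis(allyloxy)phenyl](4,5-dimethoxynaphthalen-1-yl)methanol F6. Pd(PPh3)4 (cat.) and morpholine in THF at room temperature then transfer both allyl groups to the amine under neutral conditions that do not ionize the carbinol, and the route is rejoined at 6.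

Step 6. What may go wrong: the enzyme may bind the bulky, sparingly water-soluble diaryl substrate poorly, or the hemiketal may release the ketone too slowly, so that conversion stalls. Fallback: control of the carbinol is given up and the diastereomers are sorted after ring closure. Setting out from 10, NaBH4 in MeOH at 0 °C reduces the ketone form without selectivity to 12 and (2R,4S)-4-(2,6-dihydroxyphenyl)-4-(4,5-dimethoxynaphthalen-1-yl)butan-2-ol F7. The Mitsunobu closure of step 7 on the mixture converts them with inversion into 13 and (2S,4S)-4-(4,5-dimethoxynaphthalen-1-yl)-2-methylchroman-5-ol F8, the 2,4-cis isomer. The trans and cis chromans differ in ring conformation and should separate on silica, so that the route is rejoined at 13.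

**Further compounds**

F1 | step 4 | (2S,4R)-4-(4,5-dimethoxynaphthalen-1-yl)-2-methoxy-2-methylchroman-5-ol | COc1cccc2c([C@H]3C[C@@](C)(OC)Oc4cccc(O)c43)ccc(OC)c12
F2 | step 4 | (2S,4R)-4-(4,5-dimethoxynaphthalen-1-yl)-2-methylchromane-2,5-diol | COc1cccc2c([C@H]3C[C@@](C)(O)Oc4cccc(O)c43)ccc(OC)c12
F3 | step 4 | (4R)-4-(2,6-dihydroxyphenyl)-4-(4,5-dimethoxynaphthalen-1-yl)butan-2-one | COc1cccc2c([C@@H](CC(C)=O)c3c(O)cccc3O)ccc(OC)c12
F4 | step 4 | (2S,4R)-4-(2,6-dihydroxyphenyl)-4-(4,5-dimethoxynaphthalen-1-yl)butan-2-ol | COc1cccc2c([C@@H](C[C@H](C)O)c3c(O)cccc3O)ccc(OC)c12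
F5 | step 3 | 2,6-bis(allyloxy)benzaldehyde | O=Cc1c(OCC=C)cccc1OCC=C
F6 | step 3 | [2,6-bis(allyloxy)phenyl](4,5-dimethoxynaphthalen-1-yl)methanol (racemic) | COc1cccc2c(C(O)c3c(OCC=C)cccc3OCC=C)ccc(OC)c12
F7 | step 6 | (2R,4S)-4-(2,6-dihydroxyphenyl)-4-(4,5-dimethoxynaphthalen-1-yl)butan-2-ol | COc1cccc2c([C@H](C[C@@H](C)O)c3c(O)cccc3O)ccc(OC)c12
F8 | step 6 | (2S,4S)-4-(4,5-dimethoxynaphthalen-1-yl)-2-methylchroman-5-ol (2,4-cis) | COc1cccc2c([C@@H]3C[C@H](C)Oc4cccc(O)c43)ccc(OC)c12
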